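**Plan**

1. Retrosynthesis: remove the benzyl groups and bromine caps; cut the interflavan bond C4–C6' (Friedel–Crafts alkylation of the lower unit by a C4 cation of the upper unit); in the upper unit cut C2=C3 of ring C (ring-closing metathesis), then O1–C2 (ester) and C4a–C4 (Claisen rearrangement).
2. Enabling feature: C2 carries O1 and ring B, so at the carboxyl level O1–C2 is simply the 4-(benzyloxy)benzoate of the ring A phenol. C4 sits ortho to O1 on ring A, so an ortho-allyl group supplies C4 and C3. Methylenation of the ester and metathesis then join C2 to C3 as the enol ether of ring C.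
3. Forward order: ring A phenol → allyl ether → ortho-allyl phenol → aryl ester → enol ether → ring C (4H-chromene) → C2/C3 stereocentres → C4 ether and bromine caps → coupling with the capped lower unit → global hydrogenolysis. The lower unit is made by benzylation of (−)-epicatechin, galloylation of its 3-OH and bromination at C8.
4. Stereochemistry: C2 (R) from reagent-controlled hydroboration of the C2=C3 enol ether; C3 (R) by oxidation and hydride delivery anti to the C2 aryl group; C4 (S, 4β) by attack anti to the axial 3-OH on the C4 cation; lower unit (2R,3R) from (−)-epicatechin.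
5. Regiochemistry 4→6: bromine at C8 of the lower unit leaves only C6 free; bromine at C6 and C8 of the upper unit stops self-condensation. All three bromine atoms leave with the benzyl groups.

Key step: step 5

Remark: the facial sense of the pinene-derived borane on 8 is assumed to parallel that on 1-arylcycloalkenes; were it opposite, the reagent from (−)-α-pinene would be used.

**Route**

Step 1
Reactants: 1 3,5-bis(benzyloxy)phenol; 2 allyl bromide
Product: 3 1-(allyloxy)-3,5-bis(benzyloxy)benzene
Conditions: K2CO3, acetone, reflux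
Reagents that add atoms: none
Why: Williamson ether synthesis, SN2 attack of the phenoxide on the allylic bromide; no stereocentre.

Step 2
Reactants: 3 1-(allyloxy)-3,5-bis(benzyloxy)benzene
Product: 4 2-allyl-3,5-bis(benzyloxy)phenol
Conditions: N,N-diethylaniline, 190 °C
Reagents that add atoms: none
Why: Aromatic Claisen rearrangement ([3,3]-sigmatropic shift, then tautomerisation) places the allyl group on one of the two equivalent free ortho carbons (the future C4a), so that C4 and C3 sit ortho to the future O1; no stereocentre.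

Step 3
Reactants: 4 2-allyl-3,5-bis(benzyloxy)phenol; 5 4-(benzyloxy)benzoyl chloride
Product: 6 2-allyl-3,5-bis(benzyloxy)phenyl 4-(benzyloxy)benzoate
Conditions: Et3N, DMAP (cat.), CH2Cl2, 0 °C to rt
Reagents that add atoms: none
Why: DMAP-catalysed acylation of the phenol (nucleophilic acyl substitution) forms O1–C2 at the carboxyl oxidation level and brings in ring B; no stereocentre.

Step 4
Reactants: 6 2-allyl-3,5-bis(benzyloxy)phenyl 4-(benzyloxy)benzoate
Product: 7 2-allyl-1,5-bis(benzyloxy)-3-{[1-(4-(benzyloxy)phenyl)vinyl]oxy}benzene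
Conditions: Cp2TiMe2, toluene, 70 °C, dark; filtration through basic alumina
Reagents that add atoms: dimethyltitanocene, C[Ti](C)(C1C=CC=C1)C1C=CC=C1
Why: Petasis methylenation (carbonyl olefination of the ester by Cp2Ti=CH2 through an oxatitanacyclobutane) turns the ester carbonyl C2 into the 1,1-disubstituted enol ether needed for metathesis; no stereocentre.

Step 5
Reactants: 7 2-allyl-1,5-bis(benzyloxy)-3-{[1-(4-(benzyloxy)phenyl)vinyl]oxy}benzene
Product: 8 5,7-bis(benzyloxy)-2-[4-(benzyloxy)phenyl]-4H-chromene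
Conditions: second-generation Grubbs catalyst (5 mol %), 1,4-benzoquinone (10 mol %), degassed toluene, 60 °C
Reagents that add atoms: none
Why: Ring-closing olefin metathesis: the ruthenium alkylidene loads at the unhindered allyl terminus (C3), adds [2+2] across the 1,1-disubstituted enol ether C2=CH2, and the ruthenacyclobutane cycloreverts to the C2=C3 double bond with loss of ethylene. The closest known reaction type is ring-closing metathesis of an olefinic enol ether made by methylenation of an ester, the established entry to cyclic enol ethers including 4H-chromenes from ortho-allylphenyl esters. The six-membered pyran ring C (O1, C2, C3, C4, C4a, C8a) is closed with both alkene carbons inside the ring, the ortho relation of O1 and C4 on ring A holding the two olefins within bonding distance. No stereocentre is formed; the step delivers C2 and C3 as one prochiral, electronically biased enol ether whose faces are told apart in step 6. Chemoselectivity is needed for initiation at the allyl group and not at the enol ether (which would park the catalyst as a Fischer carbene), and against allyl-to-propenyl migration (which would contract the ring to a benzofuran); the 1,1-disubstitution of the enol ether secures the first, the quinone additive and moderate temperature the second. Neutral, acid-free conditions keep the hydrolytically labile aryl enol ether intact.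

Step 6
Reactants: 8 5,7-bis(benzyloxy)-2-[4-(benzyloxy)phenyl]-4H-chromene
Product: 10 (2R,3S)-5,7-bis(benzyloxy)-2-[4-(benzyloxy)phenyl]chroman-3-ol (2,3-trans), via chroman-3-yl(isopinocampheyl)borane 9 (not isolated)
Conditions: IpcBH2 (from (+)-α-pinene), THF, −25 °C; then NaOH, H2O2, 0 °C to rt
Reagents that add atoms: hydrogen peroxide, OO
Why: Asymmetric hydroboration–oxidation: boron adds to C3 (the β-carbon of the enol ether) and hydrogen to C2 in a syn manner on the face selected by the chiral borane, which sets C2 (R) and C3 (S) with the 2,3-trans relation, and the C–B bond is oxidised with retention.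

Step 7
Reactants: 10 (2R,3S)-5,7-bis(benzyloxy)-2-[4-(benzyloxy)phenyl]chroman-3-ol
Product: 11 (2R)-5,7-bis(benzyloxy)-2-[4-(benzyloxy)phenyl]chroman-3-one
Conditions: Dess–Martin periodinane, CH2Cl2, 0 °C to rt
Reagents that add atoms: none
Why: Dess–Martin oxidation of the secondary alcohol under near-neutral conditions should leave the enolisable C2 stereocentre untouched; the ketone is used at once.

Step 8
Reactants: 11 (2R)-5,7-bis(benzyloxy)-2-[4-(benzyloxy)phenyl]chroman-3-one
Product: 12 (2R,3R)-5,7-bis(benzyloxy)-2-[4-(benzyloxy)phenyl]chroman-3-ol (2,3-cis)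
Conditions: LiBH(s-Bu)3 (L-Selectride), THF, −78 °C; then H2O
Reagents that add atoms: none
Why: Hydride reduction of the cyclic ketone by the bulky trialkylborohydride from the face opposite the C2 aryl group should give the axial 3-OH cis to that aryl group, so C3 (R) is set under control of C2.

Step 9
Reactants: 12 (2R,3R)-5,7-bis(benzyloxy)-2-[4-(benzyloxy)phenyl]chroman-3-ol
Product: 13 (2R,3R,4S)-5,7-bis(benzyloxy)-2-[4-(benzyloxy)phenyl]-4-(2-ethoxyethoxy)chroman-3-ol (4β ether, 3,4-trans)
Conditions: DDQ, 2-ethoxyethanol, CH2Cl2, rt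
Reagents that add atoms: 2-ethoxyethanol, CCOCCO
Why: Benzylic oxidation by DDQ (hydride abstraction at C4 to the cation stabilised by the three oxygen atoms of ring A) and capture by the alcohol anti to the 3-OH should give the 4β ether, C4 (S) being set by the 2,3-cis substituents.

Step 10
Reactants: 13 (2R,3R,4S)-5,7-bis(benzyloxy)-2-[4-(benzyloxy)phenyl]-4-(2-ethoxyethoxy)chroman-3-ol
Product: 14 (2R,3R,4S)-5,7-bis(benzyloxy)-6,8-dibromo-2-[4-(benzyloxy)phenyl]-4-(2-ethoxyethoxy)chroman-3-ol
Conditions: NBS (2.1 equiv), CH2Cl2, −40 to 0 °C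
Reagents that add atoms: N-bromosuccinimide, O=C1CCC(=O)N1Br
Why: Electrophilic aromatic bromination at C6 and C8, the two most electron-rich nuclear positions of the molecule, caps ring A against self-condensation; no stereocentre is touched.

Step 11
Reactants: 15 (−)-epicatechin
Product: 16 (2R,3R)-5,7-bis(benzyloxy)-2-[3,4-bis(benzyloxy)phenyl]chroman-3-ol
Conditions: BnBr (4.4 equiv), K2CO3, DMF, N2, 0 °C to rt
Reagents that add atoms: benzyl bromide, BrCc1ccccc1
Why: Williamson benzylation of the four phenols under mild carbonate conditions, which leave the far less acidic secondary 3-OH free; both stereocentres come unchanged from the natural product.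

Step 12
Reactants: 16 (2R,3R)-5,7-bis(benzyloxy)-2-[3,4-bis(benzyloxy)phenyl]chroman-3-ol; 17 3,4,5-tris(benzyloxy)benzoic acid
Product: 18 (2R,3R)-5,7-bis(benzyloxy)-2-[3,4-bis(benzyloxy)phenyl]chroman-3-yl 3,4,5-tris(benzyloxy)benzoate
Conditions: DCC, DMAP, CH2Cl2, 0 °C to rt
Reagents that add atoms: none
Why: Steglich esterification: the acid is activated as its O-acylisourea and transferred by DMAP to the axial secondary 3-OH; acylation occurs at oxygen, so C3 keeps its configuration.

Step 13
Reactants: 18 (2R,3R)-5,7-bis(benzyloxy)-2-[3,4-bis(benzyloxy)phenyl]chroman-3-yl 3,4,5-tris(benzyloxy)benzoate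
Product: 19 (2R,3R)-5,7-bis(benzyloxy)-8-bromo-2-[3,4-bis(benzyloxy)phenyl]chroman-3-yl 3,4,5-tris(benzyloxy)benzoate
Conditions: NBS (1.0 equiv), CH2Cl2, −78 to 0 °C
Reagents that add atoms: N-bromosuccinimide, O=C1CCC(=O)N1Br
Why: Electrophilic aromatic bromination goes to C8, the more reactive of the two free positions of ring A, and so blocks it while leaving C6 free; the ester-deactivated gallate ring and ring B should not compete.

Step 14
Reactants: 14 (2R,3R,4S)-5,7-bis(benzyloxy)-6,8-dibromo-2-[4-(benzyloxy)phenyl]-4-(2-ethoxyethoxy)chroman-3-ol; 19 (2R,3R)-5,7-bis(benzyloxy)-8-bromo-2-[3,4-bis(benzyloxy)phenyl]chroman-3-yl 3,4,5-tris(benzyloxy)benzoate (2 equiv)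
Product: 20 (2R,3R)-5,7-bis(benzyloxy)-8-bromo-2-[3,4-bis(benzyloxy)phenyl]-6-[(2R,3R,4S)-5,7-bis(benzyloxy)-6,8-dibromo-2-(4-(benzyloxy)phenyl)-3-hydroxychroman-4-yl]chroman-3-yl 3,4,5-tris(benzyloxy)benzoate
Conditions: TMSOTf (cat.), 4 Å MS, CH2Cl2, −78 to −20 °C
Reagents that add atoms: none
Why: Lewis-acid ionisation of the C4 ether to the ring-A-stabilised benzylic cation and Friedel–Crafts alkylation by C6 of 19, its only free nuclear position; attack anti to the axial 3-OH and the C2 aryl group should set C4 (S, 4β, 3,4-trans), while the bromine atoms exclude reaction at C8 of 19 and self-condensation of 14.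

Step 15
Reactants: 20 protected, tribrominated dimer
Product: 21 (2R,3R)-2-(3,4-dihydroxyphenyl)-5,7-dihydroxy-6-[(2R,3R,4S)-3,5,7-trihydroxy-2-(4-hydroxyphenyl)chroman-4-yl]chroman-3-yl 3,4,5-trihydroxybenzoate
Conditions: H2 (1 atm), Pd(OH)2/C, Et3N, THF/MeOH/H2O, rt; work-up under argon
Reagents that add atoms: none
Why: Palladium-catalysed hydrogenolysis of the ten benzyl ethers and hydrodebromination of the three aryl bromides, buffered by the amine so that the gallate ester and the acid-labile interflavan bond survive; no stereocentre is touched.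

**Compound list**

1 | 3,5-bis(benzyloxy)phenol | Oc1cc(OCc2ccccc2)cc(OCc2ccccc2)c1 | starting material
2 | allyl bromide | C=CCBr | starting material
3 | 1-(allyloxy)-3,5-bis(benzyloxy)benzene | C=CCOc1cc(OCc2ccccc2)cc(OCc2ccccc2)c1 | intermediate
4 | 2-allyl-3,5-bis(benzyloxy)phenol | C=CCc1c(O)cc(OCc2ccccc2)cc1OCc1ccccc1 | intermediate
5 | 4-(benzyloxy)benzoyl chloride | O=C(Cl)c1ccc(OCc2ccccc2)cc1 | starting material
6 | 2-allyl-3,5-bis(benzyloxy)phenyl 4-(benzyloxy)benzoate | C=CCc1c(OC(=O)c2ccc(OCc3ccccc3)cc2)cc(OCc2ccccc2)cc1OCc1ccccc1 | intermediate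
7 | 2-allyl-1,5-bis(benzyloxy)-3-{[1-(4-(benzyloxy)phenyl)vinyl]oxy}benzene | C=CCc1c(OC(=C)c2ccc(OCc3ccccc3)cc2)cc(OCc2ccccc2)cc1OCc1ccccc1 | intermediate
8 | 5,7-bis(benzyloxy)-2-[4-(benzyloxy)phenyl]-4H-chromene | C1(c2ccc(OCc3ccccc3)cc2)=CCc2c(O1)cc(OCc1ccccc1)cc2OCc1ccccc1 | intermediate
9 | (isopinocampheyl)[2,3-trans-5,7-bis(benzyloxy)-2-(4-(benzyloxy)phenyl)chroman-3-yl]borane, C2 aryl α, boron β (not isolated) | C[C@H]1[C@H](B[C@H]2Cc3c(OCc4ccccc4)cc(OCc4ccccc4)cc3O[C@@H]2c2ccc(OCc3ccccc3)cc2)C[C@@H]2C[C@H]1C2(C)C | intermediate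
10 | (2R,3S)-5,7-bis(benzyloxy)-2-[4-(benzyloxy)phenyl]chroman-3-ol (2,3-trans) | O[C@H]1Cc2c(OCc3ccccc3)cc(OCc3ccccc3)cc2O[C@@H]1c1ccc(OCc2ccccc2)cc1 | intermediate
11 | (2R)-5,7-bis(benzyloxy)-2-[4-(benzyloxy)phenyl]chroman-3-one | O=C1Cc2c(OCc3ccccc3)cc(OCc3ccccc3)cc2O[C@@H]1c1ccc(OCc2ccccc2)cc1 | intermediate
12 | (2R,3R)-5,7-bis(benzyloxy)-2-[4-(benzyloxy)phenyl]chroman-3-ol (2,3-cis) | O[C@@H]1Cc2c(OCc3ccccc3)cc(OCc3ccccc3)cc2O[C@@H]1c1ccc(OCc2ccccc2)cc1 | intermediate
13 | (2R,3R,4S)-5,7-bis(benzyloxy)-2-[4-(benzyloxy)phenyl]-4-(2-ethoxyethoxy)chroman-3-ol (2,3-cis, 3,4-trans) | CCOCCO[C@H]1c2c(OCc3ccccc3)cc(OCc3ccccc3)cc2O[C@H](c2ccc(OCc3ccccc3)cc2)[C@@H]1O | intermediate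
14 | (2R,3R,4S)-5,7-bis(benzyloxy)-6,8-dibromo-2-[4-(benzyloxy)phenyl]-4-(2-ethoxyethoxy)chroman-3-ol | CCOCCO[C@H]1c2c(OCc3ccccc3)c(Br)c(OCc3ccccc3)c(Br)c2O[C@H](c2ccc(OCc3ccccc3)cc2)[C@@H]1O | intermediate
15 | (−)-epicatechin, (2R,3R) | O[C@@H]1Cc2c(O)cc(O)cc2O[C@@H]1c1ccc(O)c(O)c1 | starting material
16 | (2R,3R)-5,7-bis(benzyloxy)-2-[3,4-bis(benzyloxy)phenyl]chroman-3-ol (tetra-O-benzyl-(−)-epicatechin) | O[C@@H]1Cc2c(OCc3ccccc3)cc(OCc3ccccc3)cc2O[C@@H]1c1ccc(OCc2ccccc2)c(OCc2ccccc2)c1 | intermediate
17 | 3,4,5-tris(benzyloxy)benzoic acid | OC(=O)c1cc(OCc2ccccc2)c(OCc2ccccc2)c(OCc2ccccc2)c1 | starting material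
18 | (2R,3R)-5,7-bis(benzyloxy)-2-[3,4-bis(benzyloxy)phenyl]chroman-3-yl 3,4,5-tris(benzyloxy)benzoate | O=C(O[C@@H]1Cc2c(OCc3ccccc3)cc(OCc3ccccc3)cc2O[C@@H]1c1ccc(OCc2ccccc2)c(OCc2ccccc2)c1)c1cc(OCc2ccccc2)c(OCc2ccccc2)c(OCc2ccccc2)c1 | intermediate
19 | (2R,3R)-5,7-bis(benzyloxy)-8-bromo-2-[3,4-bis(benzyloxy)phenyl]chroman-3-yl 3,4,5-tris(benzyloxy)benzoate | O=C(O[C@@H]1Cc2c(OCc3ccccc3)cc(OCc3ccccc3)c(Br)c2O[C@@H]1c1ccc(OCc2ccccc2)c(OCc2ccccc2)c1)c1cc(OCc2ccccc2)c(OCc2ccccc2)c(OCc2ccccc2)c1 | intermediate
20 | deca-O-benzyl tribromo dimer: upper unit (2R,3R,4S) with bromine at C6 and C8, joined 4β→6 to the lower unit (2R,3R) with bromine at C8 and the tribenzylgallate on its 3-O | O=C(O[C@@H]1Cc2c(c(Br)c(OCc3ccccc3)c([C@H]3c4c(OCc5ccccc5)c(Br)c(OCc5ccccc5)c(Br)c4O[C@H](c4ccc(OCc5ccccc5)cc4)[C@@H]3O)c2OCc2ccccc2)O[C@@H]1c1ccc(OCc2ccccc2)c(OCc2ccccc2)c1)c1cc(OCc2ccccc2)c(OCc2ccccc2)c(OCc2ccccc2)c1 | intermediate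
21 | epiafzelechin-(4β→6)-epicatechin 3-O-gallate (gallate on the lower unit); upper unit 2R,3R,4S, lower unit 2R,3R | O=C(O[C@@H]1Cc2c(cc(O)c([C@H]3c4c(O)cc(O)cc4O[C@H](c4ccc(O)cc4)[C@@H]3O)c2O)O[C@@H]1c1ccc(O)c(O)c1)c1cc(O)c(O)c(O)c1 | target

**Count and risks**

Total steps: 15. Longest linear sequence: 12 (steps 1 to 10, then 14 and 15).

Most likely to fail:

1. Step 14. The brominated ring A of 19 is a weak nucleophile at C6, which is flanked by two benzyloxy groups, and the dibrominated cation from 14 is inductively destabilised and crowded. The cation may therefore be lost by elimination toward the flav-3-ene or by attack on other benzyloxy-arene rings before C6 engages. The fallback gives up the caps on the electrophile and relies on stoichiometry instead of blocking. Setting out from 13 and 19, the uncapped ether 13 is added slowly to a large excess of 19 (TMSOTf cat., 4 Å MS, CH2Cl2, −78 °C). The more stable, less hindered cation should be captured at C6 of 19 before it meets a second molecule of 13, giving the 4β→6 coupled monobromide, deca-O-benzyl 8-bromo dimer F1. F1 is hydrogenolysed under the conditions of step 15, which brings the route back at 21.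

2. Step 5. Migration of the allyl double bond into conjugation, followed by ring-contracting metathesis to a benzofuran, or sequestration of the catalyst on the electron-rich enol ether, may outrun closure of ring C. The fallback forms the same C2=C3 bond reductively. Setting out from 6, oxidative cleavage of the allyl group (OsO4 cat., NaIO4, 2,6-lutidine, dioxane/H2O) gives the aldehyde 3,5-bis(benzyloxy)-2-(2-oxoethyl)phenyl 4-(benzyloxy)benzoate F2. Low-valent titanium (TiCl3, Zn, DME, reflux, high dilution) then couples the aldehyde carbon with the ester carbonyl in a McMurry-type oxo-ester cyclisation, which comes back at 8.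

3. Step 6. Facial discrimination by the chiral borane on the aryl-substituted enol ether may be insufficient, giving material of low enantiomeric purity. The fallback takes the stereochemistry from resolution instead of reagent control. Setting out from 8, hydroboration with BH3·SMe2 (THF, 0 °C) gives the racemic 2,3-trans chroman-3-ylborane F3 (not isolated). Oxidation (NaOH, H2O2) gives the racemic trans alcohol, that is 10 together with its enantiomer (2S,3R)-5,7-bis(benzyloxy)-2-[4-(benzyloxy)phenyl]chroman-3-ol F4. Preparative chromatography on a chiral stationary phase separates the two, and the route is rejoined at 10.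

**Further compounds**

F1 | step 14 | (2R,3R)-5,7-bis(benzyloxy)-8-bromo-2-[3,4-bis(benzyloxy)phenyl]-6-[(2R,3R,4R)-5,7-bis(benzyloxy)-2-(4-(benzyloxy)phenyl)-3-hydroxychroman-4-yl]chroman-3-yl 3,4,5-tris(benzyloxy)benzoate (4β, 3,4-trans; same geometry at C4 as in 20, the descriptor changing only through the sequence rule) | O=C(O[C@@H]1Cc2c(c(Br)c(OCc3ccccc3)c([C@H]3c4c(OCc5ccccc5)cc(OCc5ccccc5)cc4O[C@H](c4ccc(OCc5ccccc5)cc4)[C@@H]3O)c2OCc2ccccc2)O[C@@H]1c1ccc(OCc2ccccc2)c(OCc2ccccc2)c1)c1cc(OCc2ccccc2)c(OCc2ccccc2)c(OCc2ccccc2)c1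
F2 | step 5 | 3,5-bis(benzyloxy)-2-(2-oxoethyl)phenyl 4-(benzyloxy)benzoate | O=CCc1c(OC(=O)c2ccc(OCc3ccccc3)cc2)cc(OCc2ccccc2)cc1OCc1ccccc1
F3 | step 6 | racemic 2,3-trans-[5,7-bis(benzyloxy)-2-(4-(benzyloxy)phenyl)chroman-3-yl]borane (one enantiomer drawn) | B[C@H]1Cc2c(OCc3ccccc3)cc(OCc3ccccc3)cc2O[C@@H]1c1ccc(OCc2ccccc2)cc1
F4 | step 6 | (2S,3R)-5,7-bis(benzyloxy)-2-[4-(benzyloxy)phenyl]chroman-3-ol (enantiomer of 10) | O[C@@H]1Cc2c(OCc3ccccc3)cc(OCc3ccccc3)cc2O[C@H]1c1ccc(OCc2ccccc2)cc1
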